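**Retrosynthetic overview** (azulene numbering of the target; ring A = cyclopentane C1, C2, C3, C3a, C8a; ring B = seven-membered ring C3a, C4–C8, C8a)
1. The C4 ester comes off to jaeschkeanadiol; the C4 carbinol comes from a C4 ketone by reduction directed by the C3 hydroxyl; the C6 methyl comes from a C6 enol triflate.
2. Ring B is opened at C8–C8a by a retro-oxy-Cope step to a cis-1,2-dialkenylcyclopropanolate in which C4, C5 and C6 form the three-membered ring.
3. That cyclopropanolate comes from a cyclopentenyl acylsilane (C4) and the enolate of methyl vinyl ketone (C5–C8); a Brook rearrangement reverses the polarity of the acyl carbon C4.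
4. Enabling feature: in ring B the oxygen-bearing C4 and the alkene carbon C6 both sit on C5, C4 is flanked by C3a (next to quaternary C8a) and C6 by C7=C8. Ring B is therefore a masked cyclohepta-1,4-diene (C3a=C4 enol, C6=C7), the retron of a dialkenylcyclopropane Cope rearrangement.
5. Ring order: ring A first (ring contraction of (S)-terpinen-4-ol, which supplies C3), then the transient cyclopropane, then ring B.

Key step: step 6

Remark: (S)-(+)-terpinen-4-ol is taken to be used in high enantiomeric purity (lots of lower purity would be enriched first); every other stereocentre is derived from its carbinol carbon.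

**Route**

Step 1
Reactants: 1 (S)-(+)-terpinen-4-ol
Product: 2 triethyl{[(1S)-4-methyl-1-(propan-2-yl)cyclohex-3-en-1-yl]oxy}silane
Conditions: TESOTf, 2,6-lutidine, CH2Cl2, 0 °C
Reagents that add atoms: triethylsilyl trifluoromethanesulfonate, CC[Si](CC)(CC)OS(=O)(=O)C(F)(F)F
Why: Silyl triflate silylation of a tertiary alcohol leaves the stereocentre untouched and installs the bulky ether that later shields one face of ring A.

Step 2
Reactants: 2 silyl ether
Product: 3 (3S)-6-oxo-3-(propan-2-yl)-3-[(triethylsilyl)oxy]heptanal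
Conditions: O3, CH2Cl2, −78 °C; PPh3, −78 °C → rt
Reagents that add atoms: ozone, [O-][O+]=O
Why: Ozonolysis of the only alkene with reductive work-up should give the 1,6-keto aldehyde without touching the stereocentre.

Step 3
Reactants: 3 keto aldehyde
Product: 4 (5R)-2-methyl-5-(propan-2-yl)-5-[(triethylsilyl)oxy]cyclopent-1-ene-1-carbaldehyde
Conditions: Bn2NH·CF3CO2H (cat.), toluene, 50 °C
Reagents that add atoms: none
Why: Amine-catalysed intramolecular aldol condensation (5-exo attack of the aldehyde enamine on the methyl ketone, then loss of water from the new aldol) should give the cyclopentenecarbaldehyde; the silyl ether is a much poorer leaving group than the new hydroxyl, so dehydration should go toward the methyl-bearing carbon.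

Step 4
Reactants: 4 enal
Product: 5 [dimethyl(phenyl)silyl][(5R)-2-methyl-5-(propan-2-yl)-5-(triethylsilyloxy)cyclopent-1-en-1-yl]methanol (both carbinol epimers)
Conditions: PhMe2SiLi, THF, −78 °C; NH4Cl (aq) at −78 °C
Reagents that add atoms: dimethyl(phenyl)silyllithium, [Li][Si](C)(C)c1ccccc1
Why: 1,2-Addition of a silyllithium to an aldehyde; the new carbinol centre forms unselectively and is removed in step 5, and the cold quench is meant to forestall Brook rearrangement of the allylic α-silyl alkoxide.

Step 5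
Reactants: 5 α-silyl alcohol
Product: 6 [dimethyl(phenyl)silyl][(5R)-2-methyl-5-(propan-2-yl)-5-(triethylsilyloxy)cyclopent-1-en-1-yl]methanone
Conditions: (COCl)2, DMSO, CH2Cl2, −78 °C; Et3N, −78 → 0 °C
Reagents that add atoms: none
Why: Swern oxidation is a standard way to turn an α-hydroxysilane into the acylsilane without acid or strong base.

Step 6
Reactants: 6 acylsilane; 7 2-(trimethylsilyloxy)buta-1,3-diene
Product: 12 (3R,8aR)-4-[dimethyl(phenyl)silyloxy]-8a-methyl-3-(propan-2-yl)-3-(triethylsilyloxy)-1,2,3,5,8,8a-hexahydroazulen-6-yl trifluoromethanesulfonate, via lithium buta-1,3-dien-2-olate 8 (not isolated), via lithium alkoxide adduct 9 (not isolated), via lithium cis-dialkenylcyclopropanolate 10 (not isolated), via ring-expanded lithium enolate 11 (not isolated)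
Conditions: 7, MeLi, THF, 0 °C; then 6, −80 → 0 °C; then PhNTf2, −78 → 0 °C; NH4Cl (aq)
Reagents that add atoms: N-phenylbis(trifluoromethanesulfonimide), O=S(=O)(N(c1ccccc1)S(=O)(=O)C(F)(F)F)C(F)(F)F
Why: Enolate 8 adds to the acylsilane carbonyl of 6 to give alkoxide 9, whose 1,2-Brook rearrangement (silicon from C4 to oxygen) turns the former acyl carbon into an allyl-stabilised carbanion that attacks the vinyl ketone carbonyl (3-exo-trig) and closes the transient cyclopropane of 10 with the two alkenyl groups cis, the two oxygens being held together on the other face by the bridging lithium. The closest known reaction type is the Brook-rearrangement-mediated [3+4] annulation of alkenyl acylsilanes with lithium enolates of alkenyl methyl ketones, which runs through such a cis-1,2-dialkenylcyclopropanolate and its anionic oxy-Cope rearrangement. Ring B is then closed by the [3,3]-sigmatropic shift of 10 through a boat transition state, which makes the C8–C8a bond, breaks the C4–C6 cyclopropane bond and releases the ring strain, the alkoxide on C6 lowering the barrier enough to offset the methyl group on the reacting alkene terminus. The only new stereocentre, quaternary C8a, is set by chirality transfer from the cyclopropane, whose configuration is fixed by the C3 triethylsilyl ether: pushed by the geminal isopropyl group over one face of the cyclopentene, it should make both the cyclopropanation and the sigmatropic shift take place on the opposite face, so that C8 ends up trans and the 8a-methyl cis to the silyloxy group. The step needs 1,2-addition in place of conjugate addition (the β-carbon of 6 is fully substituted), cis geometry in 10 (lithium chelate) and regiospecific O-triflation (enolate 11 is formed only toward C7 by the rearrangement and is trapped before it can equilibrate), while the C3a=C4 silyl enol ether keeps the second carbonyl masked and distinct.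

Step 7
Reactants: 12 enol triflate
Product: 13 {[(3R,8aR)-6,8a-dimethyl-3-(propan-2-yl)-3-(triethylsilyloxy)-1,2,3,5,8,8a-hexahydroazulen-4-yl]oxy}dimethyl(phenyl)silane
Conditions: MeMgBr, Fe(acac)3 (5 mol %), THF–NMP, −30 °C
Reagents that add atoms: methylmagnesium bromide, C[Mg]Br
Why: Iron-catalysed Kumada-type cross-coupling of an alkenyl triflate should place the methyl group on C6 and leave the alkene at C6=C7, where the enolate fixed it.

Step 8
Reactants: 13 silyl dienol ether
Product: 15 (3R,3aR,8aR)-3-hydroxy-6,8a-dimethyl-3-(propan-2-yl)-1,2,3,3a,8,8a-hexahydroazulen-4(5H)-one, via silyl-protected trans-fused ketone 14 (not isolated)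
Conditions: Bu4NF, AcOH, THF, −40 °C; then HF·pyridine, 0 °C
Reagents that add atoms: none
Why: Buffered fluoride cleaves only the enol silyl ether, and the enol should be protonated at C3a on the face opposite the bulky C3 silyloxy group (kinetic C-protonation, which should also be the thermodynamically preferred outcome, with the C4 carbonyl anti to the isopropyl group); this gives 3a-H trans to the 8a-methyl, and acidic fluoride then removes the tertiary silyl ether without base so the β,γ-unsaturated aldol should survive.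

Step 9
Reactants: 15 β-hydroxy ketone
Product: 16 jaeschkeanadiol [(3R,3aS,4S,8aR)-6,8a-dimethyl-3-(propan-2-yl)-1,2,3,3a,4,5,8,8a-octahydroazulene-3,4-diol]
Conditions: Me4NBH(OAc)3, MeCN–AcOH, −20 °C
Reagents that add atoms: none
Why: Evans–Saksena reduction: the C3 hydroxyl binds the triacetoxyborohydride and delivers hydride to the face of the C4 ketone it overlooks, which should give the 1,3-anti diol (C4–OH trans to C3–OH).

Step 10
Reactants: 16 jaeschkeanadiol; 17 4-acetoxybenzoyl chloride
Product: 18 (3R,3aS,4S,8aR)-3-hydroxy-6,8a-dimethyl-3-(propan-2-yl)-1,2,3,3a,4,5,8,8a-octahydroazulen-4-yl 4-acetoxybenzoate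
Conditions: pyridine, DMAP (cat.), CH2Cl2, 0 °C → rt
Reagents that add atoms: none
Why: Acylation with an acid chloride under nucleophilic catalysis should occur only at the secondary C4 hydroxyl, the tertiary C3 hydroxyl being too hindered.

Step 11
Reactants: 18 acetate-protected ester
Product: 19 ferutinine
Conditions: pyrrolidine, CH2Cl2, 0 °C
Reagents that add atoms: none
Why: Aminolysis of the aryl acetate, which is far more electrophilic than the hindered secondary benzoate, should free the phenol.

**Compound list**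
1 | (S)-(+)-terpinen-4-ol, (1S)-4-methyl-1-(propan-2-yl)cyclohex-3-en-1-ol | CC1=CC[C@](O)(C(C)C)CC1 | starting material
2 | triethyl{[(1S)-4-methyl-1-(propan-2-yl)cyclohex-3-en-1-yl]oxy}silane | CC1=CC[C@](O[Si](CC)(CC)CC)(C(C)C)CC1 | intermediate
3 | (3S)-6-oxo-3-(propan-2-yl)-3-[(triethylsilyl)oxy]heptanal | CC(=O)CC[C@@](O[Si](CC)(CC)CC)(C(C)C)CC=O | intermediate
4 | (5R)-2-methyl-5-(propan-2-yl)-5-[(triethylsilyl)oxy]cyclopent-1-ene-1-carbaldehyde | O=CC1=C(C)CC[C@@]1(O[Si](CC)(CC)CC)C(C)C | intermediate
5 | [dimethyl(phenyl)silyl][(5R)-2-methyl-5-(propan-2-yl)-5-(triethylsilyloxy)cyclopent-1-en-1-yl]methanol, both carbinol epimers | OC(C1=C(C)CC[C@@]1(O[Si](CC)(CC)CC)C(C)C)[Si](C)(C)c2ccccc2 | intermediate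
6 | [dimethyl(phenyl)silyl][(5R)-2-methyl-5-(propan-2-yl)-5-(triethylsilyloxy)cyclopent-1-en-1-yl]methanone | O=C(C1=C(C)CC[C@@]1(O[Si](CC)(CC)CC)C(C)C)[Si](C)(C)c2ccccc2 | intermediate
7 | 2-(trimethylsilyloxy)buta-1,3-diene | C=CC(=C)O[Si](C)(C)C | starting material
8 | lithium buta-1,3-dien-2-olate | [Li]OC(=C)C=C | intermediate
9 | lithium alkoxide of the 1,2-adduct (C4 carbinol carbon bearing silyl, cyclopentenyl and the 2-oxobut-3-enyl chain; configuration at C4 not defined) | C=CC(=O)CC(O[Li])(C1=C(C)CC[C@@]1(O[Si](CC)(CC)CC)C(C)C)[Si](C)(C)c2ccccc2 | intermediate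
10 | lithium 2-[dimethyl(phenyl)silyloxy]-2-[(5R)-cyclopentenyl]-1-vinylcyclopropan-1-olate, alkenyl groups cis, ring carbons on the face of ring A opposite the triethylsilyloxy group | C=C[C@@]1(O[Li])C[C@@]1(O[Si](C)(C)c2ccccc2)C3=C(C)CC[C@@]3(O[Si](CC)(CC)CC)C(C)C | intermediate
11 | lithium (3R,8aR)-4-[dimethyl(phenyl)silyloxy]-8a-methyl-3-(propan-2-yl)-3-(triethylsilyloxy)-1,2,3,5,8,8a-hexahydroazulen-6-olate | [Li]OC1=CC[C@@]2(C)CC[C@@](O[Si](CC)(CC)CC)(C(C)C)C2=C(O[Si](C)(C)c3ccccc3)C1 | intermediate
12 | (3R,8aR)-4-[dimethyl(phenyl)silyloxy]-8a-methyl-3-(propan-2-yl)-3-(triethylsilyloxy)-1,2,3,5,8,8a-hexahydroazulen-6-yl trifluoromethanesulfonate | FC(F)(F)S(=O)(=O)OC1=CC[C@@]2(C)CC[C@@](O[Si](CC)(CC)CC)(C(C)C)C2=C(O[Si](C)(C)c3ccccc3)C1 | intermediate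
13 | {[(3R,8aR)-6,8a-dimethyl-3-(propan-2-yl)-3-(triethylsilyloxy)-1,2,3,5,8,8a-hexahydroazulen-4-yl]oxy}dimethyl(phenyl)silane | CC1=CC[C@@]2(C)CC[C@@](O[Si](CC)(CC)CC)(C(C)C)C2=C(O[Si](C)(C)c3ccccc3)C1 | intermediate
14 | (3R,3aR,8aR)-6,8a-dimethyl-3-(propan-2-yl)-3-(triethylsilyloxy)-1,2,3,3a,8,8a-hexahydroazulen-4(5H)-one | CC1=CC[C@@]2(C)CC[C@@](O[Si](CC)(CC)CC)(C(C)C)[C@@H]2C(=O)C1 | intermediate
15 | (3R,3aR,8aR)-3-hydroxy-6,8a-dimethyl-3-(propan-2-yl)-1,2,3,3a,8,8a-hexahydroazulen-4(5H)-one | CC1=CC[C@@]2(C)CC[C@@](O)(C(C)C)[C@@H]2C(=O)C1 | intermediate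
16 | jaeschkeanadiol, (3R,3aS,4S,8aR)-6,8a-dimethyl-3-(propan-2-yl)-1,2,3,3a,4,5,8,8a-octahydroazulene-3,4-diol | CC1=CC[C@@]2(C)CC[C@@](O)(C(C)C)[C@@H]2[C@@H](O)C1 | intermediate
17 | 4-acetoxybenzoyl chloride | CC(=O)Oc1ccc(cc1)C(Cl)=O | starting material
18 | (3R,3aS,4S,8aR)-3-hydroxy-6,8a-dimethyl-3-(propan-2-yl)-1,2,3,3a,4,5,8,8a-octahydroazulen-4-yl 4-acetoxybenzoate | CC1=CC[C@@]2(C)CC[C@@](O)(C(C)C)[C@@H]2[C@@H](OC(=O)c2ccc(OC(C)=O)cc2)C1 | intermediate
19 | ferutinine, (3R,3aS,4S,8aR)-3-hydroxy-6,8a-dimethyl-3-(propan-2-yl)-1,2,3,3a,4,5,8,8a-octahydroazulen-4-yl 4-hydroxybenzoate | CC1=CC[C@@]2(C)CC[C@@](O)(C(C)C)[C@@H]2[C@@H](OC(=O)c2ccc(O)cc2)C1 | target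

**Totals**
Total step count: 11. Longest linear sequence: 11 steps (1 → 19).

**Steps most likely to fail**

1. Step 6. The Brook rearrangement may not start at the hindered alkoxide, the sigmatropic shift may be slowed by the fully substituted alkene terminus so that the cyclopropanolate reverts or fragments, or the facial selectivity may be poor. The fallback sets out from 4 and comes back at 14; it makes the same C8–C8a bond by a neutral rhodium-carbenoid cyclopropanation and thermal Cope rearrangement (formal [4+3]). MeMgBr is added to 4 to give the secondary alcohol F1. Dess–Martin periodinane oxidises it to the methyl ketone F2. TBSOTf and Et3N convert this into the 2-silyloxydiene F3. Rh2(OPiv)4-catalysed decomposition of methyl 2-diazobut-3-enoate in the presence of F3 should cyclopropanate the enol ether alkene on the face away from the triethylsilyloxy group and give the cis-dialkenylcyclopropane F4. On heating in toluene F4 should rearrange to the cycloheptadiene ester F5. iBu2AlH reduces the ester to the allylic alcohol F6. MsCl and Et3N give the mesylate F7, and LiEt3BH displaces it to give the 6-methyl diene F8, the tert-butyldimethylsilyl analogue of 13. Under the conditions of step 8, F8 should give 14.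

2. Step 8. Protonation at C3a may occur with poor facial selectivity, the alkene may migrate into conjugation with the ketone, or the C3 oxygen may be lost by β-elimination from the enol or enolate. The fallback sets out from 13 and comes back at 14; it replaces kinetic by thermodynamic control. Buffered fluoride cleavage of 13 that gives the cis-fused ketone F9 (alone or mixed with 14) is followed by DBU in toluene, which moves the alkene into conjugation and lets C3a epimerise, so the conjugated trans-fused enone F10 should accumulate. Thermodynamic dienolate formation with KOtBu in tBuOH–THF at 0 °C and inverse quench into AcOH (kinetic protonation at C5) should then return the β,γ-unsaturated ketone 14.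

3. Step 4. The lithium α-silyl alkoxide is allylic and may undergo Brook rearrangement before the quench, or the silyl anion may add in conjugate fashion. The fallback sets out from 4 and comes back at 6; it avoids the α-silyl carbinol. Pinnick oxidation (NaClO2, NaH2PO4, 2-methylbut-2-ene) gives the carboxylic acid F11. (COCl)2 with catalytic DMF followed by morpholine gives the morpholine amide F12. PhMe2SiLi in THF at −78 °C adds once to the amide, and the tetrahedral adduct collapses on work-up to acylsilane 6.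

**Further compounds**
F1 | step 6 | 1-[(5R)-2-methyl-5-(propan-2-yl)-5-(triethylsilyloxy)cyclopent-1-en-1-yl]ethanol, both carbinol epimers | CC(O)C1=C(C)CC[C@@]1(O[Si](CC)(CC)CC)C(C)C
F2 | step 6 | 1-[(5R)-2-methyl-5-(propan-2-yl)-5-(triethylsilyloxy)cyclopent-1-en-1-yl]ethanone | CC(=O)C1=C(C)CC[C@@]1(O[Si](CC)(CC)CC)C(C)C
F3 | step 6 | tert-butyldimethyl({1-[(5R)-2-methyl-5-(propan-2-yl)-5-(triethylsilyloxy)cyclopent-1-en-1-yl]ethenyl}oxy)silane | C=C(O[Si](C)(C)C(C)(C)C)C1=C(C)CC[C@@]1(O[Si](CC)(CC)CC)C(C)C
F4 | step 6 | methyl 2-(tert-butyldimethylsilyloxy)-2-[(5R)-cyclopentenyl]-1-vinylcyclopropane-1-carboxylate, alkenyl groups cis | C=C[C@@]1(C(=O)OC)C[C@@]1(O[Si](C)(C)C(C)(C)C)C2=C(C)CC[C@@]2(O[Si](CC)(CC)CC)C(C)C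
F5 | step 6 | methyl (3R,8aR)-4-(tert-butyldimethylsilyloxy)-8a-methyl-3-(propan-2-yl)-3-(triethylsilyloxy)-1,2,3,5,8,8a-hexahydroazulene-6-carboxylate | COC(=O)C1=CC[C@@]2(C)CC[C@@](O[Si](CC)(CC)CC)(C(C)C)C2=C(O[Si](C)(C)C(C)(C)C)C1
F6 | step 6 | [(3R,8aR)-4-(tert-butyldimethylsilyloxy)-8a-methyl-3-(propan-2-yl)-3-(triethylsilyloxy)-1,2,3,5,8,8a-hexahydroazulen-6-yl]methanol | OCC1=CC[C@@]2(C)CC[C@@](O[Si](CC)(CC)CC)(C(C)C)C2=C(O[Si](C)(C)C(C)(C)C)C1
F7 | step 6 | methanesulfonate of F6 | CS(=O)(=O)OCC1=CC[C@@]2(C)CC[C@@](O[Si](CC)(CC)CC)(C(C)C)C2=C(O[Si](C)(C)C(C)(C)C)C1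
F8 | step 6 | tert-butyl{[(3R,8aR)-6,8a-dimethyl-3-(propan-2-yl)-3-(triethylsilyloxy)-1,2,3,5,8,8a-hexahydroazulen-4-yl]oxy}dimethylsilane | CC1=CC[C@@]2(C)CC[C@@](O[Si](CC)(CC)CC)(C(C)C)C2=C(O[Si](C)(C)C(C)(C)C)C1
F9 | step 8 | (3R,3aS,8aR)-6,8a-dimethyl-3-(propan-2-yl)-3-(triethylsilyloxy)-1,2,3,3a,8,8a-hexahydroazulen-4(5H)-one, cis-fused epimer of 14 | CC1=CC[C@@]2(C)CC[C@@](O[Si](CC)(CC)CC)(C(C)C)[C@H]2C(=O)C1
F10 | step 8 | (3R,3aR,8aS)-6,8a-dimethyl-3-(propan-2-yl)-3-(triethylsilyloxy)-2,3,3a,7,8,8a-hexahydroazulen-4(1H)-one, conjugated C5=C6 enone | CC1=CC(=O)[C@H]2[C@](O[Si](CC)(CC)CC)(C(C)C)CC[C@]2(C)CC1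
F11 | step 4 | (5R)-2-methyl-5-(propan-2-yl)-5-(triethylsilyloxy)cyclopent-1-ene-1-carboxylic acid | OC(=O)C1=C(C)CC[C@@]1(O[Si](CC)(CC)CC)C(C)C
F12 | step 4 | [(5R)-2-methyl-5-(propan-2-yl)-5-(triethylsilyloxy)cyclopent-1-en-1-yl](morpholin-4-yl)methanone | O=C(N1CCOCC1)C2=C(C)CC[C@@]2(O[Si](CC)(CC)CC)C(C)C
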